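## The problem

The target is a dearomatised acylphloroglucinol. Ring A (C7, C8, C10, C26, C23, C24) is an enolised cyclohexane-1,3,5-trione; the C12–C13 bridge between C10 and C23 makes rings A and B (C10, C12, C13, C23, C26) a bicyclo[3.2.1]octane with C26 as the one-carbon ketone bridge, and cyclopentane ring C (C13, C14, C17, C22, C23) is cis-fused on the C13–C23 bond. Four ring stereocentres (C10, C13, C17, C23), two of them quaternary bridgeheads beside the C26 ketone, and the isolated side-chain centre C3 must come out as one enantiomer. C10 is tied to C23 by the bicycle and C13 to C23 by the ring fusion, so one decision, the face of ring A that the C12–C13 unit takes, fixes three centres. C17 is the only ring centre that can exist before any ring and has to make that decision; C3 has no neighbour to lean on and must be bought. The C24/C26 and C8/C26 β-diketones cannot enolise through C10 or C23 and are open to retro-Claisen cleavage by hydroxide or alkoxide. The C18 tertiary alcohol ionises in strong acid, and C3, next to a ketone, can epimerise during basic acyl transfer. The enabling feature is that ring A carries the oxygen pattern of a 1,3,5-trialkoxybenzene, that C10 and C23 are meta on it and flank the oxygen-bearing C26, and that the alkene carbons C13 and C12 are reached from C23 through exactly three atoms (C22, C17, C14). That is the geometry in which an excited alkoxyarene adds a tethered alkene across its 1,3-positions. Two points remain open in that step: the adduct is two electrons short of the trione, and the alkene could add on either flank of C23, toward C10 (wanted) or toward C7.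

## Retrosynthesis

**C5–C7.** Target 27 is cut first to the enolised β-diketone 24 and (R)-2-methylbutanoic acid 25. An acyl group carried from the arene stage would make the photosubstrate an aryl ketone, whose carbonyl excited state would displace the arene chemistry, and C3 would face every base on the way. The precursor loses five carbons, one stereocentre and the acidic triketone. The forward step must acylate carbon C7 of a 1,3-dione beside a free tertiary alcohol, without a base able to epimerise C3 or open the tricarbonyl.

**C8–C26, made in the backward direction.** Dione 24 comes by hydrolysis and loss of bromine from bromo vinylogous ester 22. Compound 22 is simplified by joining C8 to C26 and returning two electrons, which gives cage 19, a dialkoxycyclopropane beside an enol ether. This is preferred to any cut of a ring A bond because all six ring A carbons and all three oxygens stay together and the trione becomes an arene adduct. Forward, an electrophile on C7 must trigger cleavage of the C8–C26 bond with the O26 lone pair pushing, and this oxidation must outrun simple protonolysis of the cyclopropane.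

**C10–C12, C13–C23 and C8–C26 together.** Cutting all three bonds of 19 opens rings B and C and the cyclopropane and returns the flat arene–alkene 18. Cutting either ring B bond alone would ask for an alkylation or aldol closure onto a quaternary bridgehead between carbonyl groups. Compound 18 has one stereocentre where 19 has six, and no ring but the benzene. The forward reaction must be a 1,3-addition across C26, on the C10 flank and on the face chosen by C17.

**C7–Si and O–Si.** Compound 18 goes back to alcohol 16. The C7 silyl group is not in the target. It is carried because in 16 the C7 flank is the open one: C7 bears hydrogen and its neighbour O24 can lie in the ring plane, whereas C10 bears methyl and O26 is twisted. A trimethylsilyl group on C7 makes C7 the more hindered bonding site and twists O24 as well. It later leaves by ipso-bromination, which is also the first event of the oxidative opening. The forward step must metalate C7 only; C7–H is the single ring hydrogen and lies between two methoxy groups.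

**C18 methyl groups and the auxiliary.** Alcohol 16 comes from methyl ester 14, acid 13 and imide 11. Making the tertiary alcohol after the alkylation keeps a free hydroxyl away from the enolate chemistry. The forward steps must not epimerise C17.

**C17–C22.** Imide 11 is cut to imide 9 and benzylic bromide 5. C17–C14 would need a tertiary electrophile and C17–C18 an aldol with a ketone; the benzylic bond uses the most reactive electrophile against a hindered enolate and lets an oxazolidinone set C17. The forward reaction must deliver the (S) centre from the enolate face opposite the auxiliary's benzyl group.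

**Fragments.** Bromide 5 comes from alcohol 4, aldehyde 3 and 2,4,6-trimethoxytoluene 1, whose two free ring positions are equivalent. Imide 9 comes from 3,3-dimethylpent-4-enoic acid 6 and (4S)-4-benzyl-1,3-oxazolidin-2-one 7.

## Roads not taken

**Alternative 1:** Wolff ring contraction. The cut is C14–C17: ring C is derived from the six-membered ring of diazo ketone A1, in which C18 is the ketone and C17 carries the diazo group. Photolysis in methanol expels nitrogen, C14 moves from C18 to C17 and ring-contracted ester A2 results, with C18 as a methyl ester ready for two methyl additions.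
- Merits: the contraction is dependable, the cis C13–C23 fusion comes from classical annulation chemistry, and C26 is already in place as a ketal.
- Weak points: only ring C is made. C17 is set by protonation after the shift, not by the shift. C10 in A2 is an unsubstituted methylene and the C23 allyl group has all three future ring A carbons at alkene or alkane level. Ring A would still need C10 methylation, three oxidation-state adjustments and a closure that forms a non-enolisable β-diketone.
- Comparison: step by step this road is more predictable than the chosen one, whose key step has no direct precedent on a trioxygenated arene. The chosen plan sets against this a key step that delivers rings B and C and ring A with all three oxygens at once, so the remaining work is one oxidation.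

**Alternative 2:** Ring-rearrangement metathesis. The cut is C10=C12 of ring B, paired with C12=C18 of norbornene A3. The second-generation Grubbs catalyst opens the strained alkene and closes C12 onto the methacryloyl carbon C10, giving cyclopentenone ester A4 with an isopropenyl group on C17.
- Merits: a Diels–Alder reaction sets C13, C17 and C23 relative to each other, the key step is catalytic and thermal, C24 and C26 arrive at the right oxidation level, and hydration of the isopropenyl group gives C18.
- Weak points: the catalyst must open a trisubstituted norbornene alkene and close onto a 1,1-disubstituted enone alkene. The cycloaddition behind A3 must control regiochemistry, the endo/exo placement of two different acyl groups and absolute configuration together. Ring A is still missing C7 and C8, which means acylation at C10 to make the second bridgehead and a Claisen closure onto the C24 ester under conditions that also cleave the product.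
- Comparison: in scalability and catalytic character this road is better, and it reaches a bicyclic intermediate in about as many steps. The chosen plan sets against it absolute configuration from one auxiliary alkylation and a ring A that needs no further carbon–carbon bond.

**Alternative 3:** Vinylketene–alkene cycloaddition. The cuts are C13–C23 and a temporary C12–C26 bond. Triethylamine converts acid chloride A5 into vinylketene A6, whose C23=C26 bond adds to the tethered C12=C13 alkene to give vinyl cyclobutanone A7.
- Merits: it uses the same chiral tether and the same control by C17 as the chosen plan, and intramolecular ketene cycloadditions are a dependable way to make a quaternary carbon at a ring fusion without light or high dilution.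
- Weak points: the C12–C26 bond is not in the target. The four-membered ring must be expanded by inserting C10 with its methyl group between C26 and C12, where migration of C12 must win over C23. The vinyl group supplies C24 and C7 at the wrong oxidation level and C8 is absent.
- Comparison: the key step is safer than the photocycloaddition and has no flank question; that question moves to the ring expansion. The chosen plan sets against it three rings, five stereocentres and the complete oxygenated ring A in one operation.

Key step: step 10

Assumption: atom labels C1–C27 are heavy-atom positions in the target SMILES (locants inside systematic names are nomenclature locants); 23, 24 and 27 are drawn as the enol tautomer of that SMILES and are taken to exist as open hydroxy ketones, not as C18–O–C26 hemiketals.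

## Route

Step 1
Reactants: 1 2,4,6-trimethoxytoluene
Product: 3 2,4,6-trimethoxy-3-methylbenzaldehyde, via iminium salt 2 (not isolated)
Conditions: POCl3, DMF, 0 °C to 40 °C; then H2O, NaOAc
Reagents that add atoms: N,N-dimethylformamide, CN(C)C=O; water, O
Why: Vilsmeier–Haack formylation: the two free ring positions of 1 are equivalent and each is activated by three ortho/para oxygen donors, so the chloroiminium ion substitutes once to give iminium salt 2, whose acceptor character stops a second attack; aqueous work-up hydrolyses 2 to 3.

Step 2
Reactants: 3 2,4,6-trimethoxy-3-methylbenzaldehyde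
Product: 4 (2,4,6-trimethoxy-3-methylphenyl)methanol
Conditions: NaBH4, MeOH, 0 °C
Reagents that add atoms: none
Why: Borohydride reduction of an aryl aldehyde; nothing else in 3 is reducible.

Step 3
Reactants: 4 (2,4,6-trimethoxy-3-methylphenyl)methanol
Product: 5 2-(bromomethyl)-1,3,5-trimethoxy-4-methylbenzene
Conditions: PBr3, Et2O, −20 °C to 0 °C; cold aq NaHCO3 wash, used at once
Reagents that add atoms: phosphorus tribromide, BrP(Br)Br
Why: Conversion of a benzylic alcohol into the bromide through its phosphite ester; the doubly ortho-oxygenated bromide ionises easily, so it is made cold and taken directly into step 5.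

Step 4
Reactants: 6 3,3-dimethylpent-4-enoic acid; 7 (4S)-4-benzyl-1,3-oxazolidin-2-one
Product: 9 (4S)-4-benzyl-3-(3,3-dimethylpent-4-enoyl)-1,3-oxazolidin-2-one, via mixed anhydride 8 (not isolated)
Conditions: t-BuCOCl, Et3N, THF, −20 °C; then 7, LiCl, −20 °C to rt
Reagents that add atoms: none
Why: N-Acylation of the Evans auxiliary through the pivalic mixed anhydride 8; the nucleophile attacks the less hindered carbonyl of 8, and the acid has no α-stereocentre to lose.

Step 5
Reactants: 9 (4S)-4-benzyl-3-(3,3-dimethylpent-4-enoyl)-1,3-oxazolidin-2-one; 5 2-(bromomethyl)-1,3,5-trimethoxy-4-methylbenzene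
Product: 11 (4S)-4-benzyl-3-[(2S)-3,3-dimethyl-2-[(2,4,6-trimethoxy-3-methylphenyl)methyl]pent-4-enoyl]-1,3-oxazolidin-2-one, via sodium enolate 10 (not isolated)
Conditions: NaN(SiMe3)2, THF, −78 °C; then 5, −78 °C to −30 °C
Reagents that add atoms: none
Why: Evans asymmetric alkylation: the chelated Z-enolate 10 is covered on one face by the benzyl group of the auxiliary and the benzylic bromide enters from the other, which sets C17; the usual model gives the arrangement needed here, labelled S because the tertiary alkyl group outranks the arylmethyl group. A reactive benzylic bromide is the class of electrophile that such hindered imide enolates accept at low temperature.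

Step 6
Reactants: 11 the alkylated imide
Product: 13 (2S)-3,3-dimethyl-2-[(2,4,6-trimethoxy-3-methylphenyl)methyl]pent-4-enoic acid, via peroxy acid 12 (not isolated)
Conditions: LiOH, H2O2, THF–H2O, 0 °C; then Na2SO3; then 1 M HCl
Reagents that add atoms: hydrogen peroxide, OO
Why: Hydroperoxide cleavage of the N-acyl oxazolidinone: the small α-effect nucleophile attacks the exocyclic carbonyl even of hindered imides, sulfite reduces peroxy acid 12 to 13, and C17 is not enolised under these conditions; the auxiliary is recovered.

Step 7
Reactants: 13 the (2S) acid
Product: 14 methyl (2S)-3,3-dimethyl-2-[(2,4,6-trimethoxy-3-methylphenyl)methyl]pent-4-enoate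
Conditions: MeI, K2CO3, DMF, rt
Reagents that add atoms: iodomethane, CI
Why: O-Alkylation of the carboxylate (SN2 on iodomethane) gives the methyl ester without acid and without touching C17.

Step 8
Reactants: 14 the methyl ester
Product: 16 (3S)-2,4,4-trimethyl-3-[(2,4,6-trimethoxy-3-methylphenyl)methyl]hex-5-en-2-ol, via methyl ketone 15 (not isolated)
Conditions: MeMgBr (4 equiv), THF, 0 °C to rt; aq NH4Cl
Reagents that add atoms: methylmagnesium bromide, C[Mg]Br
Why: Double Grignard addition to an ester through methyl ketone 15; the C17 hydrogen is tertiary and sits between a quaternary carbon and the arylmethyl group, so enolisation toward it is slow and its configuration should be kept.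

Step 9
Reactants: 16 the tertiary alcohol
Product: 18 trimethyl{[(3S)-2,4,4-trimethyl-3-{[2,4,6-trimethoxy-3-methyl-5-(trimethylsilyl)phenyl]methyl}hex-5-en-2-yl]oxy}silane, via dilithio species 17 (not isolated)
Conditions: n-BuLi (2.5 equiv), TMEDA, THF, 0 °C to rt; then Me3SiCl, −78 °C to rt; aq NaHCO3
Reagents that add atoms: chlorotrimethylsilane, C[Si](C)(C)Cl
Why: Directed ortho-metalation: after the hydroxyl is deprotonated, n-BuLi removes the only ring hydrogen, which lies between two methoxy groups (C7), and Me3SiCl silylates carbon and oxygen. The C7 silyl group is the blocking group for the key step, and the silyl ether removes the only protic group from the photosubstrate; the electron-rich aryl silane is kept away from acid.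

Step 10
Reactants: 18 the silylated arene–alkene
Product: 19 C7-silylated tetracyclic vinylcyclopropane photoadduct (cyclopropane C8–C10–C26; enol ether C7=C24 with SiMe3 on C7; OMe on C8 and C24 and C26; C14 exo; C18 silyl ether cis to C12)
Conditions: hν (254 nm, low-pressure Hg lamp, quartz), degassed cyclohexane (0.005 M), rt
Reagents that add atoms: none
Why: Excitation of the alkoxyarene to S1 gives an intramolecular exciplex with the unactivated C12=C13 alkene; C13 bonds to C23 and C12 to C10 across the methoxy-bearing C26, and the resulting bicyclo[3.2.1]octenyl 1,3-diradical (C26 against the C8–C7–C24 allyl unit) collapses to the C8–C26 cyclopropane, while collapse onto C24 gives an isomer that step 11 carries to the same oxidation pattern. The closest known reaction type is the intramolecular arene–alkene meta photocycloaddition of ortho-alkoxy arenes through a three-atom tether, which adds 1,3 across the donor-bearing carbon. Ring C (C13, C14, C17, C22, C23) is the tether ring and closes 5-exo on the alkene by bonding at the internal carbon C13; ring B (C10, C12, C13, C23, C26) closes as a cyclopentane when the exocyclic carbon C12 reaches C10; the three-membered ring closes by radical recombination. C13 and C23 come out cis because a three-atom tether can only give a cis-fused five-membered ring, with C14 exo (syn to C26) because only there can the tether span C23 and C13; C10 follows from C23 because the alkene adds suprafacially to one face of the arene; C8 and C26 are fixed by the cage. The absolute sense comes from C17: in the folded tether the bulky C(CH3)2OSiMe3 group sits pseudo-equatorial on the forming ring C, which puts C18 cis to C12 as in the target. The step needs meta and not ortho addition, which an electron-rich arene with a simple alkene favours, and 1,3- and not 2,6-addition, which the two ortho methoxy groups enforce. It also needs the C10 and not the C7 flank, which the SiMe3 group secures by making C7 the more hindered bonding site and by twisting O24 so that it is no better a donor than O26. The adduct is acid-labile and is taken on without chromatography.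

Step 11
Reactants: 19 the photoadduct
Product: 22 9-bromo-8-methoxy-4,4,7-trimethyl-3-[2-(trimethylsilyloxy)propan-2-yl]tricyclo[5.3.1.0^{1,5}]undec-8-ene-10,11-dione (ring configuration as in 27), via bromo enol ether 20 (not isolated), via dibromo ketone 21 (not isolated)
Conditions: NBS (2.2 equiv), NaHCO3, THF–H2O, 0 °C to rt
Reagents that add atoms: N-bromosuccinimide, BrN1C(=O)CCC1=O; water, O
Why: Ipso-bromodesilylation of the vinylsilane gives bromo enol ether 20; a second electrophilic bromination with capture of the C24 oxocarbenium ion by water gives dibromo ketone 21; 21 then undergoes a Grob-type fragmentation in which the O26 lone pair pushes, the strained C8–C26 bond breaks, C7=C8 forms and bromide leaves, and water turns the C26 oxocarbenium ion into the bridging ketone. The NaHCO3 buffer keeps protons from opening the dialkoxycyclopropane without oxidation. The isomeric cyclopropane adduct, or bromine attack on the cyclopropane bond, leads to the transposed vinylogous ester (C8 ketone, C24 methoxy), which step 12 merges with 22.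

Step 12
Reactants: 22 the bromo vinylogous ester
Product: 24 8-hydroxy-3-(2-hydroxypropan-2-yl)-4,4,7-trimethyltricyclo[5.3.1.0^{1,5}]undec-8-ene-10,11-dione (ring configuration as in 27), via bromo dione 23 (not isolated)
Conditions: 1 M HCl, THF, 40 °C; then aq NaHSO3, rt
Reagents that add atoms: water, O
Why: Acid hydrolysis of the vinylogous ester and of the silyl ether gives the 2-bromo-1,3-dione 23, whose positive bromine is removed by bisulfite (reduction of an α-halo-β-dicarbonyl compound). Acid is used in place of hydroxide because the C24/C26 and C8/C26 β-diketones cannot enolise and would undergo retro-Claisen cleavage.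

Step 13
Reactants: 24 the dione; 25 (2R)-2-methylbutanoic acid
Product: 27 (1S,3S,5S,7S)-8-hydroxy-3-(2-hydroxypropan-2-yl)-4,4,7-trimethyl-9-[(2R)-2-methylbutanoyl]tricyclo[5.3.1.0^{1,5}]undec-8-ene-10,11-dione (the target), via enol ester 26 (not isolated)
Conditions: DCC, DMAP, CH2Cl2, 0 °C to rt; 1 M HCl wash
Reagents that add atoms: none
Why: Carbodiimide coupling gives enol ester 26 (either enol oxygen converges) and DMAP then moves the acyl group from oxygen to C7 through the acylpyridinium enolate ion pair, the standard route to 2-acylcyclohexane-1,3-diones. The hindered tertiary alcohol is not acylated, no strong base is present to epimerise C3, and the product is held as its chelated enol.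

## Compound list

1 | 2,4,6-trimethoxytoluene | Cc1c(OC)cc(OC)cc1OC | starting material
2 | (2,4,6-trimethoxy-3-methylbenzylidene)dimethyliminium dichlorophosphate | COc1cc(OC)c(C)c(OC)c1C=[N+](C)C.[O-]P(=O)(Cl)Cl | intermediate
3 | 2,4,6-trimethoxy-3-methylbenzaldehyde | COc1cc(OC)c(C)c(OC)c1C=O | intermediate
4 | (2,4,6-trimethoxy-3-methylphenyl)methanol | COc1cc(OC)c(C)c(OC)c1CO | intermediate
5 | 2-(bromomethyl)-1,3,5-trimethoxy-4-methylbenzene | COc1cc(OC)c(C)c(OC)c1CBr | intermediate
6 | 3,3-dimethylpent-4-enoic acid | C=CC(C)(C)CC(=O)O | starting material
7 | (4S)-4-benzyl-1,3-oxazolidin-2-one | O=C1N[C@@H](Cc2ccccc2)CO1 | starting material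
8 | 3,3-dimethylpent-4-enoic 2,2-dimethylpropanoic anhydride | C=CC(C)(C)CC(=O)OC(=O)C(C)(C)C | intermediate
9 | (4S)-4-benzyl-3-(3,3-dimethylpent-4-enoyl)-1,3-oxazolidin-2-one | O=C1OC[C@H](Cc2ccccc2)N1C(=O)CC(C)(C)C=C | intermediate
10 | sodium (Z)-enolate of 9 (O and the tertiary alkyl group cis) | [Na+].[O-]/C(=C\C(C)(C)C=C)N1C(=O)OC[C@@H]1Cc1ccccc1 | intermediate
11 | (4S)-4-benzyl-3-[(2S)-3,3-dimethyl-2-[(2,4,6-trimethoxy-3-methylphenyl)methyl]pent-4-enoyl]-1,3-oxazolidin-2-one | O=C1OC[C@H](Cc2ccccc2)N1C(=O)[C@@H](Cc1c(OC)cc(OC)c(C)c1OC)C(C)(C)C=C | intermediate
12 | (2S)-3,3-dimethyl-2-[(2,4,6-trimethoxy-3-methylphenyl)methyl]pent-4-eneperoxoic acid | OOC(=O)[C@@H](Cc1c(OC)cc(OC)c(C)c1OC)C(C)(C)C=C | intermediate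
13 | (2S)-3,3-dimethyl-2-[(2,4,6-trimethoxy-3-methylphenyl)methyl]pent-4-enoic acid | OC(=O)[C@@H](Cc1c(OC)cc(OC)c(C)c1OC)C(C)(C)C=C | intermediate
14 | methyl (2S)-3,3-dimethyl-2-[(2,4,6-trimethoxy-3-methylphenyl)methyl]pent-4-enoate | COC(=O)[C@@H](Cc1c(OC)cc(OC)c(C)c1OC)C(C)(C)C=C | intermediate
15 | (3S)-4,4-dimethyl-3-[(2,4,6-trimethoxy-3-methylphenyl)methyl]hex-5-en-2-one | CC(=O)[C@@H](Cc1c(OC)cc(OC)c(C)c1OC)C(C)(C)C=C | intermediate
16 | (3S)-2,4,4-trimethyl-3-[(2,4,6-trimethoxy-3-methylphenyl)methyl]hex-5-en-2-ol | COc1cc(OC)c(C)c(OC)c1C[C@H](C(C)(C)O)C(C)(C)C=C | intermediate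
17 | dilithio derivative of 16 (lithium alkoxide at C18–O, aryllithium at C7) | [Li]c1c(OC)c(C)c(OC)c(C[C@H](C(C)(C)O[Li])C(C)(C)C=C)c1OC | intermediate
18 | trimethyl{[(3S)-2,4,4-trimethyl-3-{[2,4,6-trimethoxy-3-methyl-5-(trimethylsilyl)phenyl]methyl}hex-5-en-2-yl]oxy}silane | C[Si](C)(C)c1c(OC)c(C)c(OC)c(C[C@H](C(C)(C)O[Si](C)(C)C)C(C)(C)C=C)c1OC | intermediate
19 | C7-silylated meta photoadduct: tetracycle with cyclopropane C8–C10–C26 and enol ether C7=C24; SiMe3 on C7, OMe on C8, C24 and C26, CH3 on C10; ring C cis-fused at C13–C23 with C14 exo (syn to C26); C18–OSiMe3 group cis to C12 | C1([Si](C)(C)C)[C@]4(OC)[C@]2(C)C[C@H]3C(C)(C)[C@@H](C(C)(C)O[Si](C)(C)C)C[C@@]3(C=1OC)[C@@]24OC | intermediate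
20 | bromo enol ether: 19 with Br in place of SiMe3 on C7 | C1(Br)[C@]4(OC)[C@]2(C)C[C@H]3C(C)(C)[C@@H](C(C)(C)O[Si](C)(C)C)C[C@@]3(C=1OC)[C@@]24OC | intermediate
21 | dibromo ketone: cage of 19 with C7 as CBr2 and C24 as ketone, cyclopropane C8–C10–C26 intact | C1(Br)(Br)[C@]4(OC)[C@]2(C)C[C@H]3C(C)(C)[C@@H](C(C)(C)O[Si](C)(C)C)C[C@@]3(C1=O)[C@@]24OC | intermediate
22 | 9-bromo-8-methoxy-4,4,7-trimethyl-3-[2-(trimethylsilyloxy)propan-2-yl]tricyclo[5.3.1.0^{1,5}]undec-8-ene-10,11-dione (ring configuration as in 27; Br on C7, OMe on C8) | BrC1=C(OC)[C@]2(C)C[C@H]3C(C)(C)[C@@H](C(C)(C)O[Si](C)(C)C)C[C@@]3(C1=O)C2=O | intermediate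
23 | 9-bromo-8-hydroxy-3-(2-hydroxypropan-2-yl)-4,4,7-trimethyltricyclo[5.3.1.0^{1,5}]undec-8-ene-10,11-dione (ring configuration as in 27) | BrC1=C(O)[C@]2(C)C[C@H]3C(C)(C)[C@@H](C(C)(C)O)C[C@@]3(C1=O)C2=O | intermediate
24 | 8-hydroxy-3-(2-hydroxypropan-2-yl)-4,4,7-trimethyltricyclo[5.3.1.0^{1,5}]undec-8-ene-10,11-dione (ring configuration as in 27) | C1=C(O)[C@]2(C)C[C@H]3C(C)(C)[C@@H](C(C)(C)O)C[C@@]3(C1=O)C2=O | intermediate
25 | (2R)-2-methylbutanoic acid | CC[C@@H](C)C(=O)O | starting material
26 | enol ester of 24: (2R)-2-methylbutanoate on the C8 enol oxygen (ring configuration as in 27) | C1=C(OC(=O)[C@H](C)CC)[C@]2(C)C[C@H]3C(C)(C)[C@@H](C(C)(C)O)C[C@@]3(C1=O)C2=O | intermediate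
27 | (1S,3S,5S,7S)-8-hydroxy-3-(2-hydroxypropan-2-yl)-4,4,7-trimethyl-9-[(2R)-2-methylbutanoyl]tricyclo[5.3.1.0^{1,5}]undec-8-ene-10,11-dione | CC[C@@H](C)C(=O)C1=C(O)[C@]2(C)C[C@H]3C(C)(C)[C@@H](C(C)(C)O)C[C@@]3(C1=O)C2=O | target

## Step count and risks

Total steps: 13. Longest linear sequence: 12 (1, 3, 4, 5, 11, 13, 14, 16, 18, 19, 22, 24, 27).

**Step 10 (key step).**
- What may go wrong: unproductive decay of the excited state. The fully substituted, twisted trioxygenated chromophore has not been tried in this reaction and could relax by valence isomerisation, lose the aryl silyl group, or add in the ortho mode, so that no meta adduct builds up.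
- Fallback: a thermal, cationic [5+2] cycloaddition that forms the same bonds C13–C23 and C10–C12 without light. It sets out from ester 14 and returns at dione 24.
- BCl3 cleaves the doubly flanked, twisted O26 methyl ether, and the freed phenol closes onto the ester to give (3S)-5,7-dimethoxy-8-methyl-3-(2-methylbut-3-en-2-yl)-3,4-dihydro-2H-chromen-2-one F1. Only an ortho phenol can lactonise.
- Excess MeMgBr opens the lactone to 2-[(2S)-3-hydroxy-3-methyl-2-(2-methylbut-3-en-2-yl)butyl]-3,5-dimethoxy-6-methylphenol F2.
- Silylation of both hydroxyls and methanolysis of the aryl silyl ether alone leaves the tertiary trimethylsilyl ether F3.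
- Wessely oxidation with Pb(OAc)4, then acid, ionises the o-quinol acetate to a phenoxonium ion. Its ortho carbons C23 and C10 add the tethered alkene across the C26 carbonyl, and the dimethoxyallyl cation left on C24–C7–C8 loses one O-methyl group to give the vinylogous ester F4.
- The acid treatment of step 12 converts F4 into 24.
- In this variant the flank is decided by which ortho oxygen is free; an O24 lactone isomer would have to be separated at F1.

**Step 5.**
- What may go wrong: slow C-alkylation. A neopentyl-type imide enolate meets a benzylic bromide with two ortho substituents, so enolate decomposition and self-condensation of the electron-rich bromide can take over.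
- Fallback: form the hindered C17–C14 bond by sigmatropic rearrangement. It sets out from bromide 5 and returns at acid 13.
- The unhindered lithium enolate of 3-methylbut-2-en-1-yl acetate is alkylated with 5 to give 3-methylbut-2-en-1-yl 3-(2,4,6-trimethoxy-3-methylphenyl)propanoate F5.
- An enantioselective Ireland–Claisen rearrangement of F5 through a boron enolate carrying a chiral 1,2-diphenylethane-1,2-diamine bis-sulfonamide ligand would give 13 directly. The rearrangement through the silyl ketene acetal, followed by resolution of the acid as a 1-phenylethylammonium salt, is the plain alternative.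

**Step 11.**
- What may go wrong: proton-induced opening of the dialkoxycyclopropane before the second bromination, which leaves C26 as a CH(OMe) carbon and loses the oxidation level; or bromination at further sites if the reagent is in excess.
- Fallback: single-electron oxidative opening in place of bromination. It sets out from 19 and returns at 24.
- FeCl3 in DMF with pyridine, the reagent used for oxidative cleavage of oxycyclopropanes, should open the C8–C26 bond and give the 9-(trimethylsilyl) vinylogous ester F6.
- 1 M HCl then removes the silyl groups and hydrolyses the vinylogous ester to 24, and no bromine has to be removed.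

**Step 13.**
- What may go wrong: partial epimerisation of C3 through the acylpyridinium ion or a ketene, or incomplete migration of the acyl group from oxygen to C7.
- Fallback: carbanion acylation in place of acyl transfer. It sets out from bromide 22 and acid 25 and returns at 27.
- Acid 25 is converted into (2R)-N-methoxy-N,2-dimethylbutanamide F7.
- Bromine–magnesium exchange on 22 (i-PrMgCl·LiCl, THF, −78 °C) and acylation of the vinylmagnesium species with F7 give the C7-acylated vinylogous ester F8.
- 1 M HCl hydrolyses the vinylogous ester and the silyl ether of F8 to 27.

## Further compounds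

F1 | step 10 | (3S)-5,7-dimethoxy-8-methyl-3-(2-methylbut-3-en-2-yl)-3,4-dihydro-2H-chromen-2-one | O=C1Oc2c(C)c(OC)cc(OC)c2C[C@H]1C(C)(C)C=C
F2 | step 10 | 2-[(2S)-3-hydroxy-3-methyl-2-(2-methylbut-3-en-2-yl)butyl]-3,5-dimethoxy-6-methylphenol | COc1cc(OC)c(C)c(O)c1C[C@H](C(C)(C)O)C(C)(C)C=C
F3 | step 10 | 3,5-dimethoxy-6-methyl-2-[(2S)-3-methyl-2-(2-methylbut-3-en-2-yl)-3-(trimethylsilyloxy)butyl]phenol | COc1cc(OC)c(C)c(O)c1C[C@H](C(C)(C)O[Si](C)(C)C)C(C)(C)C=C
F4 | step 10 | 8-methoxy-4,4,7-trimethyl-3-[2-(trimethylsilyloxy)propan-2-yl]tricyclo[5.3.1.0^{1,5}]undec-8-ene-10,11-dione (ring configuration as in 27) | C1=C(OC)[C@]2(C)C[C@H]3C(C)(C)[C@@H](C(C)(C)O[Si](C)(C)C)C[C@@]3(C1=O)C2=O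
F5 | step 5 | 3-methylbut-2-en-1-yl 3-(2,4,6-trimethoxy-3-methylphenyl)propanoate | COc1cc(OC)c(C)c(OC)c1CCC(=O)OCC=C(C)C
F6 | step 11 | 8-methoxy-4,4,7-trimethyl-9-(trimethylsilyl)-3-[2-(trimethylsilyloxy)propan-2-yl]tricyclo[5.3.1.0^{1,5}]undec-8-ene-10,11-dione (ring configuration as in 27) | C[Si](C)(C)C1=C(OC)[C@]2(C)C[C@H]3C(C)(C)[C@@H](C(C)(C)O[Si](C)(C)C)C[C@@]3(C1=O)C2=O
F7 | step 13 | (2R)-N-methoxy-N,2-dimethylbutanamide | CC[C@@H](C)C(=O)N(C)OC
F8 | step 13 | 8-methoxy-4,4,7-trimethyl-9-[(2R)-2-methylbutanoyl]-3-[2-(trimethylsilyloxy)propan-2-yl]tricyclo[5.3.1.0^{1,5}]undec-8-ene-10,11-dione (ring configuration as in 27) | CC[C@@H](C)C(=O)C1=C(OC)[C@]2(C)C[C@H]3C(C)(C)[C@@H](C(C)(C)O[Si](C)(C)C)C[C@@]3(C1=O)C2=O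
A1 | alternative 1 | α-diazo ketone of the cis-fused hydrindanone (C18 ketone, diazo group on C17, C26 as dioxolane, allyl on C23) | C1C[C@H]2C(C)(C)C(=O)C(=[N+]=[N-])C[C@@]2(CC=C)C13OCCO3
A2 | alternative 1 | ring-contracted diquinane methyl ester | C1C[C@H]2C(C)(C)[C@@H](C(=O)OC)C[C@@]2(CC=C)C13OCCO3
A3 | alternative 2 | Diels–Alder norbornene (C12=C18 alkene, gem-dimethyl bridge C14, ester and methacryloyl group on C23) | CC1=C[C@H]2C(C)(C)[C@@H]1C[C@@]2(C(=O)OC)C(=O)C(C)=C
A4 | alternative 2 | cis-fused cyclopentenone ester with isopropenyl on C17 | CC1=C[C@H]2C(C)(C)[C@@H](C(C)=C)C[C@@]2(C(=O)OC)C1=O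
A5 | alternative 3 | (E)-2-substituted but-2-enoyl chloride carrying the chiral tether | C/C=C(\C[C@H](C(C)(C)O[Si](C)(C)C(C)(C)C)C(C)(C)C=C)C(Cl)=O
A6 | alternative 3 | vinylketene derived from A5 | C=CC(=C=O)C[C@H](C(C)(C)O[Si](C)(C)C(C)(C)C)C(C)(C)C=C
A7 | alternative 3 | vinyl cyclobutanone fused to ring C (bicyclo[3.2.0]heptanone) | C1[C@H]2C(C)(C)[C@@H](C(C)(C)O[Si](C)(C)C(C)(C)C)C[C@@]2(C=C)C1=O
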